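**Plan**
- Retrosynthesis: the shifted (retro) polyene and the C4=C5/C6=C7 diene are cut back to a C8' carbinol (vinylogous dehydration, proton from C4). The C7'–C8' bond is cut next (alkenyllithium plus the commercial C30 aldehyde 8'-apo-β-caroten-8'-al). Then the saturated ring is opened at C2'–C3' (metathesis, then hydrogenation), then C6'–C1' (allylzincation of a silylalkyne), then the C5' centre (auxiliary-controlled allylation).
- Forward: the open chain C3'–C4'–C5'(Me)–C6'(=C7')–C1'(Me)2–C2' is assembled first, with the stereocentre, the quaternary carbon and the exocyclic olefin geometry already in place. The saturated ring is then closed, the chain is joined at C7'–C8', and the unsaturated ring's diene and the shifted polyene arise in the last step.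
- Feature that allows the closure: C2' and C3' are the only adjacent unsubstituted methylenes of the C1'–C6' ring, remote from C5' and from C6'=C7'. The two arms ending in them are geminal on the trigonal C6', and one is anchored by the gem-dimethyl C1', so they can be offered as two terminal vinyl groups. Closing here avoids olefination of a hindered, epimerisable 2,2,6-trimethylcyclohexanone.
- Stereochemistry: C5' (S) comes from an Evans allylation. The C6'=C7' geometry comes from a syn carbozincation that leaves silicon cis to the C5' arm; silicon is then replaced with retention by I, Li and C8'. The E chain comes from the aldehyde and from elimination through the extended cation.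

Key step: step 7

Remark: carotenoid numbering is used (unsaturated ring C1–C6, chain C7–C15 and C15'–C7', saturated ring C1'–C6'). The target is read as (5'S,6E,6'E)-4,5'-retro-β,β-carotene. Carbinol centres that are destroyed later (C8' of 19; C4 and C6' in the fallbacks) are formed as epimer mixtures.

Step 1
Reactants: 1 (R)-4-benzyl-3-propanoyl-1,3-oxazolidin-2-one; 2 allyl iodide
Product: 4 (R)-4-benzyl-3-[(S)-2-methylpent-4-enoyl]-1,3-oxazolidin-2-one, via sodium (Z)-enolate 3 (not isolated)
Conditions: NaN(SiMe3)2, THF, −78 °C; then 2, −78 → −45 °C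
Reagents that add atoms: none
Why: Evans asymmetric alkylation: the chelated (Z)-enolate should be allylated on the face opposite the benzyl group, which sets the future C5' centre as (S).

Step 2
Reactants: 4
Product: 5 (S)-2-methylpent-4-en-1-ol
Conditions: LiBH4, MeOH (1 equiv), Et2O, 0 °C
Reagents that add atoms: none
Why: Reductive cleavage of the N-acyl oxazolidinone should release the primary alcohol without touching the α-stereocentre and return the auxiliary.

Step 3
Reactants: 5
Product: 6 (S)-2-methylpent-4-enal
Conditions: TEMPO (10 mol %), PhI(OAc)2, CH2Cl2, rt; solution used directly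
Reagents that add atoms: none
Why: Oxoammonium (TEMPO) oxidation is a neutral way to an α-branched aldehyde that should not epimerise it; the volatile product is carried on in solution.

Step 4
Reactants: 6
Product: 7 (S)-1,1-dibromo-3-methylhexa-1,5-diene
Conditions: CBr4, PPh3, Zn, CH2Cl2, rt; then 6, 0 °C → rt
Reagents that add atoms: carbon tetrabromide, BrC(Br)(Br)Br
Why: Corey–Fuchs dibromo-olefination (Wittig-type reaction of Ph3P=CBr2), kept neutral by zinc, adds the carbon that becomes C7' without epimerising the adjacent centre.

Step 5
Reactants: 7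
Product: 9 (S)-trimethyl(3-methylhex-5-en-1-yn-1-yl)silane, via lithium acetylide 8 (not isolated)
Conditions: n-BuLi (2.1 equiv), THF, −78 → 0 °C; then Me3SiCl, −78 °C → rt
Reagents that add atoms: chlorotrimethylsilane, C[Si](C)(C)Cl
Why: Second half of the Corey–Fuchs sequence (Br/Li exchange and Fritsch–Buttenberg–Wiechell-type rearrangement) gives the acetylide, and C-silylation installs the group that later holds the place of the polyene chain.

Step 6
Reactants: 9; 10 prenyl bromide
Product: 13 trimethyl[(1E,3S)-3-methyl-2-(2-methylbut-3-en-2-yl)hexa-1,5-dien-1-yl]silane, via prenylzinc bromide 11 (not isolated), via alkenylzinc bromide 12 (not isolated)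
Conditions: 10, Zn dust, THF, 0 °C; then 9, THF, 50 °C; sat. aq. NH4Cl, 0 °C
Reagents that add atoms: none
Why: Allylzincation of a 1-silylalkyne (zinc-ene carbometalation): the prenyl group should add through its γ-carbon to the alkyne carbon remote from silicon in a six-membered syn transition state, creating the quaternary C1' with its vinyl group and, after protonolysis with retention, leaving silicon cis to the C5' arm (E).

Step 7
Reactants: 13
Product: 14 trimethyl{(E)-[(6S)-2,2,6-trimethylcyclohex-3-en-1-ylidene]methyl}silane
Conditions: second-generation Hoveyda–Grubbs catalyst RuCl2(H2IMes)(=CH-C6H4-2-OiPr) (5 mol %), 1,4-benzoquinone (10 mol %), toluene (0.01 M), 60 °C, argon sparge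
Reagents that add atoms: none
Why: Ring-closing olefin metathesis by the Chauvin mechanism: the ruthenium alkylidene should load on the unhindered allyl terminus (future C3'), add [2+2] to the vinyl group on the quaternary carbon (future C2') and cyclorevert with loss of ethene, forming C2'=C3', which step 8 saturates. The closest known reaction type is ring-closing metathesis of 1,7-dienes that carry an allylic quaternary centre. The six-membered ring closes through the terminal alkene carbons of two arms that are geminal on the trigonal C6', a closure favoured by the gem-dimethyl group at C1' in the tether. No stereocentre is created; C5' is not adjacent to a reacting carbon and should stay (S), and the exocyclic C6'=C7' geometry is carried through untouched. The step needs chemoselectivity for the two monosubstituted olefins over the trisubstituted vinylsilane, which its position between a quaternary and a tertiary carbon and its silyl group should secure. High dilution with removal of ethene should suppress dimerisation, and benzoquinone should suppress double-bond migration by ruthenium hydrides.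

Step 8
Reactants: 14
Product: 15 trimethyl{(E)-[(6S)-2,2,6-trimethylcyclohexylidene]methyl}silane
Conditions: H2 (3 atm), RhCl(PPh3)3 (5 mol %), benzene, rt
Reagents that add atoms: none
Why: Homogeneous hydrogenation with RhCl(PPh3)3 discriminates by substitution, so the cis-disubstituted ring olefin should be saturated while the hindered trisubstituted vinylsilane survives, completing the C2'–C3' single bond.

Step 9
Reactants: 15
Product: 16 (3S,E)-2-(iodomethylidene)-1,1,3-trimethylcyclohexane
Conditions: N-iodosuccinimide, 2,6-lutidine (0.3 equiv), (CF3)2CHOH, 0 °C, dark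
Reagents that add atoms: N-iodosuccinimide, O=C1CCC(=O)N1I
Why: Electrophilic ipso-iododesilylation: iodonium attack at the silicon-bearing carbon gives a β-silyl cation that should lose silicon after the least-motion rotation, so iodine replaces silicon with retention (E), the fluorinated alcohol speeding desilylation.

Step 10
Reactants: 16; 17 8'-apo-β-caroten-8'-al (all-trans)
Product: 19 (5'S,6'E,8'RS)-5',8'-dihydro-β,β-caroten-8'-ol, via alkenyllithium 18 (not isolated)
Conditions: t-BuLi (2 equiv), Et2O, −78 °C; then 17 in THF, −78 → −40 °C; sat. aq. NH4Cl; crude product used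
Reagents that add atoms: none
Why: Iodine–lithium exchange gives a configurationally stable alkenyllithium that should add 1,2 to the non-enolisable C8' aldehyde and form the C7'–C8' bond; the new carbinol centre is removed in step 11.

Step 11
Reactants: 19
Product: 20 (5'S,6E,6'E)-4,5'-retro-β,β-carotene
Conditions: p-TsOH·H2O (2 mol %), CH2Cl2, −20 → 0 °C, dark, argon; Et3N; then heptane, 80 °C; crystallisation
Reagents that add atoms: none
Why: Acid-induced vinylogous dehydration (the retinol-to-anhydroretinol type of 1,n-elimination): ionisation of the doubly allylic C8' hydroxyl gives a cation delocalised from C6' to C5, and loss of the aligned allylic proton at C4 should shift every chain double bond by one position and give the extended all-E retro system, while the C5' hydrogen, held in the plane of C6'=C7' by allylic 1,3-strain with C8', is not aligned for loss.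

**Compound list**
1 | (R)-4-benzyl-3-propanoyl-1,3-oxazolidin-2-one | CCC(=O)N1[C@H](Cc2ccccc2)COC1=O | starting material
2 | allyl iodide | C=CCI | starting material
3 | sodium (Z)-enolate of 1 | C/C=C(\[O-])N1[C@H](Cc2ccccc2)COC1=O.[Na+] | intermediate
4 | (R)-4-benzyl-3-[(S)-2-methylpent-4-enoyl]-1,3-oxazolidin-2-one | C=CC[C@H](C)C(=O)N1[C@H](Cc2ccccc2)COC1=O | intermediate
5 | (S)-2-methylpent-4-en-1-ol | C=CC[C@H](C)CO | intermediate
6 | (S)-2-methylpent-4-enal | C=CC[C@H](C)C=O | intermediate
7 | (S)-1,1-dibromo-3-methylhexa-1,5-diene | C=CC[C@H](C)C=C(Br)Br | intermediate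
8 | lithium (S)-3-methylhex-5-en-1-yn-1-ide | C=CC[C@H](C)C#[C-].[Li+] | intermediate
9 | (S)-trimethyl(3-methylhex-5-en-1-yn-1-yl)silane | C=CC[C@H](C)C#C[Si](C)(C)C | intermediate
10 | prenyl bromide (1-bromo-3-methylbut-2-ene) | CC(C)=CCBr | starting material
11 | prenylzinc bromide | CC(C)=CC[Zn]Br | intermediate
12 | bromo[(1Z,3S)-3-methyl-2-(2-methylbut-3-en-2-yl)-1-(trimethylsilyl)hexa-1,5-dien-1-yl]zinc | C=CC[C@H](C)/C(=C(/[Zn]Br)[Si](C)(C)C)C(C)(C)C=C | intermediate
13 | trimethyl[(1E,3S)-3-methyl-2-(2-methylbut-3-en-2-yl)hexa-1,5-dien-1-yl]silane | C=CC[C@H](C)/C(=C\[Si](C)(C)C)C(C)(C)C=C | intermediate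
14 | trimethyl{(E)-[(6S)-2,2,6-trimethylcyclohex-3-en-1-ylidene]methyl}silane | C[C@H]1CC=CC(C)(C)/C1=C/[Si](C)(C)C | intermediate
15 | trimethyl{(E)-[(6S)-2,2,6-trimethylcyclohexylidene]methyl}silane | C[C@H]1CCCC(C)(C)/C1=C/[Si](C)(C)C | intermediate
16 | (3S,E)-2-(iodomethylidene)-1,1,3-trimethylcyclohexane | C[C@H]1CCCC(C)(C)/C1=C/I | intermediate
17 | 8'-apo-β-caroten-8'-al (all-trans) | O=C/C(C)=C/C=C/C(C)=C/C=C/C=C(C)/C=C/C=C(C)/C=C/C1=C(C)CCCC1(C)C | starting material
18 | {(E)-[(6S)-2,2,6-trimethylcyclohexylidene]methyl}lithium | C[C@H]1CCCC(C)(C)/C1=C/[Li] | intermediate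
19 | (5'S,6'E,8'RS)-5',8'-dihydro-β,β-caroten-8'-ol | C[C@H]1CCCC(C)(C)/C1=C/C(O)/C(C)=C/C=C/C(C)=C/C=C/C=C(C)/C=C/C=C(C)/C=C/C2=C(C)CCCC2(C)C | intermediate
20 | (5'S,6E,6'E)-4,5'-retro-β,β-carotene | CC1=CCCC(C)(C)\C1=C/C=C(C)/C=C/C=C(C)/C=C/C=C/C(C)=C/C=C/C(C)=C/C=C1\[C@@H](C)CCCC1(C)C | target

**Count**
Total steps: 11. Longest linear sequence: 11 steps (1 → 20); 2, 10 and 17 are bought.

**Steps most likely to fail**

Step 11. The delocalised cation may lose a proton at the wrong site (C5', which would give the ordinary β-ring, or the C5 methyl group), or the acid may re-protonate the product and scramble double-bond geometry. The fallback sets out from 17 and 16 and comes back at 20; it makes the retro system on the C30 part alone, where C4 is the only ring position that can lose a proton. Aldehyde 17 is reduced (NaBH4, EtOH/THF, 0 °C) to 8'-apo-β-caroten-8'-ol F1. Brief acid treatment (HCl in EtOH, 0 °C), the anhydroretinol reaction itself, should give 4,5-didehydro-8',5-retro-8'-apo-β-carotene F2, which ends in a C8' methylidene. A Mizoroki–Heck coupling of alkenyl iodide 16 with this terminal diene (Pd(OAc)2, P(o-tol)3, Ag2CO3, DMF, 40 °C) should form C7'–C8' and, by β-hydride elimination from C8', the C8'=C9' bond of 20.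

Step 6. The carbometalation may stall at the branched, silicon-capped alkyne while a quaternary centre is being formed, the allylic zinc reagent may lose its γ-selectivity, or the α-silyl alkenylzinc may equilibrate geometrically before protonolysis. The fallback sets out from 6 and comes back at 20; it closes the same ring bond at the ketone stage and attaches the chain through an acetylide.
- Aldehyde 6 is allylated by prenylzinc bromide 11 at its γ-carbon (THF, 0 °C) to (5S)-3,3,5-trimethylocta-1,7-dien-4-ol F3.
- Dess–Martin oxidation gives (S)-3,3,5-trimethylocta-1,7-dien-4-one F4.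
- Ring-closing metathesis (second-generation Grubbs catalyst RuCl2(=CHPh)(PCy3)(H2IMes), CH2Cl2, 40 °C) gives (S)-2,2,6-trimethylcyclohex-3-en-1-one F5, and H2 over Pd/C gives (S)-2,2,6-trimethylcyclohexan-1-one F6.
- Aldehyde 17 is homologated with the Ohira–Bestmann reagent (K2CO3, MeOH/THF) to the terminal alkyne 7',8'-didehydro-7'-apo-β-carotene F7.
- The magnesium acetylide of F7 (EtMgBr, THF) adds to F6 in the presence of LaCl3·2LiCl to give (5'S,6'RS)-7',8'-didehydro-5',6'-dihydro-β,β-caroten-6'-ol F8.
- NaAlH2(OCH2CH2OMe)2 reduces the triple bond trans to (5'S,6'RS)-5',6'-dihydro-β,β-caroten-6'-ol F9.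
- The acid of step 11 should ionise F9 at C6' to the same delocalised cation and give 20. Loss of the C5' proton to the β-ring is a greater hazard here, because the exocyclic olefin is not in place beforehand.

Step 7. Metathesis may stall at the neopentyl-type vinyl group, or ruthenium hydrides may move the double bonds. The fallback sets out from 13 and comes back at 14. Lemieux–Johnson cleavage of the two terminal vinyl groups (OsO4 cat., NaIO4, 2,6-lutidine, dioxane/H2O; the shielded vinylsilane should be spared) gives (4S,E)-2,2,4-trimethyl-3-[(trimethylsilyl)methylidene]hexanedial F10. Intramolecular McMurry coupling (TiCl3(DME)1.5, Zn–Cu, DME, reflux, slow addition) should close the C2'=C3' olefin of 14.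

**Further compounds**
F1 | step 11 | 8'-apo-β-caroten-8'-ol | OC/C(C)=C/C=C/C(C)=C/C=C/C=C(C)/C=C/C=C(C)/C=C/C1=C(C)CCCC1(C)C
F2 | step 11 | (6E)-4,5-didehydro-8',5-retro-8'-apo-β-carotene | CC1=CCCC(C)(C)\C1=C/C=C(C)/C=C/C=C(C)/C=C/C=C/C(C)=C/C=C/C(C)=C
F3 | step 6 | (5S)-3,3,5-trimethylocta-1,7-dien-4-ol | C=CC[C@H](C)C(O)C(C)(C)C=C
F4 | step 6 | (S)-3,3,5-trimethylocta-1,7-dien-4-one | C=CC[C@H](C)C(=O)C(C)(C)C=C
F5 | step 6 | (S)-2,2,6-trimethylcyclohex-3-en-1-one | C[C@H]1CC=CC(C)(C)C1=O
F6 | step 6 | (S)-2,2,6-trimethylcyclohexan-1-one | C[C@H]1CCCC(C)(C)C1=O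
F7 | step 6 | 7',8'-didehydro-7'-apo-β-carotene | C#C/C(C)=C/C=C/C(C)=C/C=C/C=C(C)/C=C/C=C(C)/C=C/C1=C(C)CCCC1(C)C
F8 | step 6 | (5'S,6'RS)-7',8'-didehydro-5',6'-dihydro-β,β-caroten-6'-ol | C[C@H]1CCCC(C)(C)C1(O)C#C/C(C)=C/C=C/C(C)=C/C=C/C=C(C)/C=C/C=C(C)/C=C/C2=C(C)CCCC2(C)C
F9 | step 6 | (5'S,6'RS)-5',6'-dihydro-β,β-caroten-6'-ol | C[C@H]1CCCC(C)(C)C1(O)/C=C/C(C)=C/C=C/C(C)=C/C=C/C=C(C)/C=C/C=C(C)/C=C/C2=C(C)CCCC2(C)C
F10 | step 7 | (4S,E)-2,2,4-trimethyl-3-[(trimethylsilyl)methylidene]hexanedial | O=CC[C@H](C)/C(=C\[Si](C)(C)C)C(C)(C)C=O
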